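**Strategy**

Everything rests on reading the C3 carbinol/C4 ketone pair of ring C (the pyranone ring) as the oxidised form of a C3=C4 enol double bond. Ring C is therefore closed by olefin metathesis between the silyl enol ether of a ring A acetophenone (C4) and the vinyl group (C3) of an enantioenriched aryl 1-arylallyl ether whose carbinol carbon is C2. In one operation this forges C3=C4, closes the six-membered ring and gives a 4-silyloxy-2H-chromene set up for a C2-controlled Rubottom oxidation to the trans 3-oxy-4-ketone. The prenyl group is added afterwards, by Stille coupling at a C8 bromide, since it would compete in both metathesis and epoxidation.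

Key step: step 8

Remarks: atom numbers C2, C3, C4, C5, C8 refer to the chromanone skeleton of the target (ring A = benzo ring, ring C = pyranone ring). TIPSO = triisopropylsilyloxy, TBSO = tert-butyldimethylsilyloxy.
Assumption: the iridium catalyst is taken to follow the usual sense of induction for cinnamyl carbonates, so that the (Sa,Sc,Sc) phosphoramidite gives the (S) ether; if the sense proved opposite, the mirror-image ligand would be used.

**Route**

Step 1
Reactants: 1 1-(2,6-dihydroxy-4-methoxyphenyl)ethanone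
Product: 2 1-(3-bromo-2,6-dihydroxy-4-methoxyphenyl)ethanone
Conditions: NBS (1.0 equiv), MeCN, 0 °C
Reagents that add atoms: N-bromosuccinimide, O=C1CCC(=O)N1Br
Why: Electrophilic aromatic bromination of the phloroglucinol-type ring; the two free ring positions are equivalent by symmetry, so one equivalent of NBS should give a single monobromide.

Step 2
Reactants: 2 1-(3-bromo-2,6-dihydroxy-4-methoxyphenyl)ethanone
Product: 3 1-[3-bromo-2-hydroxy-4-methoxy-6-(TIPSO)phenyl]ethanone
Conditions: TIPSCl (1.05 equiv), imidazole, DMF, 0 °C to rt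
Reagents that add atoms: triisopropylsilyl chloride, CC(C)[Si](Cl)(C(C)C)C(C)C
Why: Sterically governed mono-silylation: the bulky silyl chloride should take the hydroxyl next to the ring hydrogen, while the hydroxyl flanked by bromine stays free and hydrogen-bonded to the acetyl group.

Step 3
Reactants: 4 methyl (E)-4-hydroxycinnamate
Product: 5 methyl (E)-3-[4-(TIPSO)phenyl]prop-2-enoate
Conditions: TIPSCl, imidazole, DMF, rt
Reagents that add atoms: triisopropylsilyl chloride, CC(C)[Si](Cl)(C(C)C)C(C)C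
Why: Standard phenol silylation; the TIPS aryl ether should resist the aryloxide and methoxide present in step 6 better than a smaller silyl group.

Step 4
Reactants: 5 methyl (E)-3-[4-(TIPSO)phenyl]prop-2-enoate
Product: 6 (E)-3-[4-(TIPSO)phenyl]prop-2-en-1-ol
Conditions: i-Bu2AlH (2.3 equiv), CH2Cl2, −78 °C; Rochelle salt work-up
Reagents that add atoms: none
Why: 1,2-Reduction of the enoate by the aluminium hydride should give the (E)-allylic alcohol without touching the aryl silyl ether.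

Step 5
Reactants: 6 (E)-3-[4-(TIPSO)phenyl]prop-2-en-1-ol
Product: 7 methyl (E)-3-[4-(TIPSO)phenyl]prop-2-en-1-yl carbonate
Conditions: ClCO2Me, pyridine, CH2Cl2, 0 °C
Reagents that add atoms: methyl chloroformate, COC(=O)Cl
Why: O-Acylation with the chloroformate supplies the linear allylic carbonate that ionises on iridium.

Step 6
Reactants: 3 1-[3-bromo-2-hydroxy-4-methoxy-6-(TIPSO)phenyl]ethanone; 7 methyl (E)-3-[4-(TIPSO)phenyl]prop-2-en-1-yl carbonate
Product: 9 1-[3-bromo-4-methoxy-2-({(1S)-1-[4-(TIPSO)phenyl]prop-2-en-1-yl}oxy)-6-(TIPSO)phenyl]ethanone, via lithium aryloxide 8 (not isolated)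
Conditions: LiN(SiMe3)2 (1.0 equiv), THF, 0 °C; then 7, [Ir(cod)Cl]2 (2 mol%), (Sa,Sc,Sc)-O,O'-(1,1'-binaphthyl-2,2'-diyl) N,N-bis(1-phenylethyl)phosphoramidite (4 mol%, pre-activated with n-PrNH2), THF, rt
Reagents that add atoms: none
Why: Iridium-catalysed asymmetric allylic etherification (Hartwig type): the aryloxide attacks the aryl-substituted terminus of the allyl iridium intermediate on the face fixed by the cyclometalated phosphoramidite, which sets C2 of the branched ether as (S) under catalyst control.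

Step 7
Reactants: 9 1-[3-bromo-4-methoxy-2-({(1S)-1-[4-(TIPSO)phenyl]prop-2-en-1-yl}oxy)-6-(TIPSO)phenyl]ethanone
Product: 11 3-bromo-1-[1-(TBSO)ethenyl]-4-methoxy-2-({(1S)-1-[4-(TIPSO)phenyl]prop-2-en-1-yl}oxy)-6-(TIPSO)benzene, via potassium enolate 10 (not isolated)
Conditions: KN(SiMe3)2 (1.1 equiv), THF, −78 °C; then TBSCl, −78 to 0 °C
Reagents that add atoms: tert-butyldimethylsilyl chloride, CC(C)(C)[Si](C)(C)Cl
Why: Kinetic enolisation of the methyl ketone (its only acidic C–H) and O-silylation should give the silyl enol ether under base-only conditions that cannot ionise the benzylic allylic ether at C2.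

Step 8
Reactants: 11 3-bromo-1-[1-(TBSO)ethenyl]-4-methoxy-2-({(1S)-1-[4-(TIPSO)phenyl]prop-2-en-1-yl}oxy)-6-(TIPSO)benzene
Product: 12 (2S)-8-bromo-4-(TBSO)-7-methoxy-5-(TIPSO)-2-[4-(TIPSO)phenyl]-2H-chromene
Conditions: second-generation Grubbs catalyst (H2IMes)(PCy3)Cl2Ru=CHPh (5–10 mol%), degassed toluene (0.01 M), 60 °C, argon sweep
Reagents that add atoms: none
Why: Ring-closing olefin metathesis by the Chauvin mechanism: the ruthenium benzylidene should first exchange with the unhindered monosubstituted vinyl group, and the resulting alkylidene at C3 should engage the 1,1-disubstituted silyl enol ether through a ruthenacyclobutane ([2+2]/retro-[2+2]), releasing ethylene and leaving the C3=C4 double bond. The closest known reaction type is silyl enol ether–ene ring-closing metathesis of aryl silyl enol ethers carrying an ortho heteroatom-tethered allyl group, which gives cyclic silyl enol ethers such as 4-silyloxy-1,2-dihydroquinolines. Ring C is closed as a six-membered ring with the new double bond endocyclic, a closure favoured by the two olefins being held ortho to each other on ring A. No stereocentre is formed; C2 carries no acidic hydrogen under these neutral conditions, passes through unchanged and later controls C3. The step needs initiation at the vinyl group and not at the enol ether (which would give an unreactive Fischer-type carbene), and this is secured by the steric difference between a monosubstituted and a flanked 1,1-disubstituted alkene. It also needs the absence of a second ring-closing partner, secured by keeping C8 as a bromide instead of a prenyl group, while the two blocked ortho positions suppress Claisen rearrangement of the aryl allyl ether.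

Step 9
Reactants: 12 (2S)-8-bromo-4-(TBSO)-7-methoxy-5-(TIPSO)-2-[4-(TIPSO)phenyl]-2H-chromene
Product: 14 (2R,3R)-8-bromo-3-(TBSO)-7-methoxy-5-(TIPSO)-2-[4-(TIPSO)phenyl]chroman-4-one, via silyloxy epoxide 13 (not isolated)
Conditions: mCPBA (1.05 equiv), NaHCO3 (buffer), CH2Cl2, −20 to 0 °C
Reagents that add atoms: meta-chloroperoxybenzoic acid, O=C(OO)c1cccc(Cl)c1
Why: Rubottom oxidation: the peracid should epoxidise the electron-rich C3=C4 enol ether on the face opposite the C2 aryl group, and opening of the silyloxy oxirane with 1,4-silyl shift gives the 3-silyloxy-4-ketone, so C3 is set as (R), trans to C2, by substrate control.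

Step 10
Reactants: 14 (2R,3R)-8-bromo-3-(TBSO)-7-methoxy-5-(TIPSO)-2-[4-(TIPSO)phenyl]chroman-4-one; 15 tributyl(3-methylbut-2-en-1-yl)stannane
Product: 16 (2R,3R)-3-(TBSO)-7-methoxy-8-(3-methylbut-2-en-1-yl)-5-(TIPSO)-2-[4-(TIPSO)phenyl]chroman-4-one
Conditions: Pd2(dba)3 (5 mol%), XPhos (12 mol%), LiCl, DMF, 90 °C
Reagents that add atoms: none
Why: Stille cross-coupling under neutral conditions should tolerate the silyloxy ketone and both stereocentres, and reductive elimination from the less hindered primary end of the allyl palladium intermediate should give the linear prenyl group at C8.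

Step 11
Reactants: 16 (2R,3R)-3-(TBSO)-7-methoxy-8-(3-methylbut-2-en-1-yl)-5-(TIPSO)-2-[4-(TIPSO)phenyl]chroman-4-one
Product: 17 (2R,3R)-3,5-dihydroxy-2-(4-hydroxyphenyl)-7-methoxy-8-(3-methylbut-2-en-1-yl)chroman-4-one
Conditions: Bu4NF/AcOH (1:1, excess), THF, 0 °C to rt
Reagents that add atoms: none
Why: Fluoride-mediated cleavage of all three silyl ethers under acetic acid buffering keeps the phenols protonated, which should avoid base-triggered ring opening or epimerisation of the dihydroflavonol and leaves the prenyl olefin untouched.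

**Compound list**

1 | 1-(2,6-dihydroxy-4-methoxyphenyl)ethanone | CC(=O)c1c(O)cc(OC)cc1O | starting material
2 | 1-(3-bromo-2,6-dihydroxy-4-methoxyphenyl)ethanone | CC(=O)c1c(O)cc(OC)c(Br)c1O | intermediate
3 | 1-[3-bromo-2-hydroxy-4-methoxy-6-(TIPSO)phenyl]ethanone | CC(=O)c1c(O[Si](C(C)C)(C(C)C)C(C)C)cc(OC)c(Br)c1O | intermediate
4 | methyl (E)-4-hydroxycinnamate | COC(=O)/C=C/c1ccc(O)cc1 | starting material
5 | methyl (E)-3-[4-(TIPSO)phenyl]prop-2-enoate | COC(=O)/C=C/c1ccc(O[Si](C(C)C)(C(C)C)C(C)C)cc1 | intermediate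
6 | (E)-3-[4-(TIPSO)phenyl]prop-2-en-1-ol | OC/C=C/c1ccc(O[Si](C(C)C)(C(C)C)C(C)C)cc1 | intermediate
7 | methyl (E)-3-[4-(TIPSO)phenyl]prop-2-en-1-yl carbonate | COC(=O)OC/C=C/c1ccc(O[Si](C(C)C)(C(C)C)C(C)C)cc1 | intermediate
8 | lithium 2-acetyl-6-bromo-5-methoxy-3-(TIPSO)phenoxide | [Li+].CC(=O)c1c(O[Si](C(C)C)(C(C)C)C(C)C)cc(OC)c(Br)c1[O-] | intermediate (not isolated)
9 | 1-[3-bromo-4-methoxy-2-({(1S)-1-[4-(TIPSO)phenyl]prop-2-en-1-yl}oxy)-6-(TIPSO)phenyl]ethanone | CC(=O)c1c(O[Si](C(C)C)(C(C)C)C(C)C)cc(OC)c(Br)c1O[C@H](c1ccc(O[Si](C(C)C)(C(C)C)C(C)C)cc1)C=C | intermediate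
10 | potassium 1-[3-bromo-4-methoxy-2-({(1S)-1-[4-(TIPSO)phenyl]prop-2-en-1-yl}oxy)-6-(TIPSO)phenyl]ethen-1-olate | [K+].C=C([O-])c1c(O[Si](C(C)C)(C(C)C)C(C)C)cc(OC)c(Br)c1O[C@H](c1ccc(O[Si](C(C)C)(C(C)C)C(C)C)cc1)C=C | intermediate (not isolated)
11 | 3-bromo-1-[1-(TBSO)ethenyl]-4-methoxy-2-({(1S)-1-[4-(TIPSO)phenyl]prop-2-en-1-yl}oxy)-6-(TIPSO)benzene | C=C(O[Si](C)(C)C(C)(C)C)c1c(O[Si](C(C)C)(C(C)C)C(C)C)cc(OC)c(Br)c1O[C@H](c1ccc(O[Si](C(C)C)(C(C)C)C(C)C)cc1)C=C | intermediate
12 | (2S)-8-bromo-4-(TBSO)-7-methoxy-5-(TIPSO)-2-[4-(TIPSO)phenyl]-2H-chromene | COc1cc(O[Si](C(C)C)(C(C)C)C(C)C)c2c(c1Br)O[C@H](c1ccc(O[Si](C(C)C)(C(C)C)C(C)C)cc1)C=C2O[Si](C)(C)C(C)(C)C | intermediate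
13 | 3,4-epoxide of 12 (4-silyloxy oxirane, oxirane oxygen trans to the C2 aryl group) | COc1cc(O[Si](C(C)C)(C(C)C)C(C)C)c2c(c1Br)O[C@H](c1ccc(O[Si](C(C)C)(C(C)C)C(C)C)cc1)[C@H]3O[C@@]23O[Si](C)(C)C(C)(C)C | intermediate (not isolated)
14 | (2R,3R)-8-bromo-3-(TBSO)-7-methoxy-5-(TIPSO)-2-[4-(TIPSO)phenyl]chroman-4-one | COc1cc(O[Si](C(C)C)(C(C)C)C(C)C)c2c(c1Br)O[C@H](c1ccc(O[Si](C(C)C)(C(C)C)C(C)C)cc1)[C@@H](O[Si](C)(C)C(C)(C)C)C2=O | intermediate
15 | tributyl(3-methylbut-2-en-1-yl)stannane | CCCC[Sn](CCCC)(CCCC)CC=C(C)C | starting material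
16 | (2R,3R)-3-(TBSO)-7-methoxy-8-(3-methylbut-2-en-1-yl)-5-(TIPSO)-2-[4-(TIPSO)phenyl]chroman-4-one | COc1cc(O[Si](C(C)C)(C(C)C)C(C)C)c2c(c1CC=C(C)C)O[C@H](c1ccc(O[Si](C(C)C)(C(C)C)C(C)C)cc1)[C@@H](O[Si](C)(C)C(C)(C)C)C2=O | intermediate
17 | (2R,3R)-3,5-dihydroxy-2-(4-hydroxyphenyl)-7-methoxy-8-(3-methylbut-2-en-1-yl)chroman-4-one | COc1cc(O)c2c(c1CC=C(C)C)O[C@H](c1ccc(O)cc1)[C@@H](O)C2=O | target

**Step count and risks**

Total step count: 11. Longest linear sequence: 9 steps (steps 3, 4, 5, 6, 7, 8, 9, 10, 11, from compound 4).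

Steps most likely to fail:

Step 6. The doubly ortho-substituted, chelating aryloxide may attack the allyl iridium intermediate slowly, so that branched-to-linear selectivity and enantioselectivity drop, and the electron-rich benzylic ether may re-ionise and lose its configuration. The fallback sets out from 6 (with phenol 3) and comes back at 9. Sharpless asymmetric epoxidation of 6 (Ti(OiPr)4, L-(+)-diethyl tartrate, t-BuOOH, 4 Å sieves, CH2Cl2, −20 °C) should give the epoxy alcohol [(2S,3S)-3-[4-(TIPSO)phenyl]oxiran-2-yl]methanol F1. Opening of F1 by phenol 3 at the benzylic carbon with inversion, mediated by Ti(OiPr)4, should give the diol 1-[3-bromo-2-({(1R,2S)-2,3-dihydroxy-1-[4-(TIPSO)phenyl]propyl}oxy)-4-methoxy-6-(TIPSO)phenyl]ethanone F2. Garegg–Samuelsson deoxygenation of the terminal diol (PPh3, I2, imidazole, toluene, 80 °C) then gives 9.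

Step 8. Ring closure onto the flanked 1,1-disubstituted enol ether may be slow, so that isomerisation of the allyl ether by ruthenium hydride species, loss of the enol silyl group or catalyst decomposition takes over. The fallback sets out from 9 and comes back at 14, closing the same bond on an all-carbon diene:
- Reduction of the ketone (LiBH4, THF) should give the benzylic alcohol 1-[3-bromo-4-methoxy-2-({(1S)-1-[4-(TIPSO)phenyl]prop-2-en-1-yl}oxy)-6-(TIPSO)phenyl]ethanol F3.
- Dehydration with the Burgess reagent should give the styrene 3-bromo-1-ethenyl-4-methoxy-2-({(1S)-1-[4-(TIPSO)phenyl]prop-2-en-1-yl}oxy)-6-(TIPSO)benzene F4.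
- Diene ring-closing metathesis with the same catalyst should give (2S)-8-bromo-7-methoxy-5-(TIPSO)-2-[4-(TIPSO)phenyl]-2H-chromene F5.
- Dihydroxylation anti to the C2 aryl group (OsO4 cat., NMO) should give (2R,3S,4S)-8-bromo-7-methoxy-5-(TIPSO)-2-[4-(TIPSO)phenyl]chromane-3,4-diol F6.
- Selective oxidation of the benzylic C4 alcohol (MnO2, CH2Cl2) should give (2R,3R)-8-bromo-3-hydroxy-7-methoxy-5-(TIPSO)-2-[4-(TIPSO)phenyl]chroman-4-one F7.
- Silylation (TBSOTf, 2,6-lutidine) returns 14.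

Step 10. Oxidative addition at the bromide flanked by two oxygen substituents may be slow, with protodebromination or coupling through the tertiary allyl terminus (1,1-dimethylallyl isomer) competing. The fallback sets out from 14 and comes back at 16. Stille coupling with allyltributylstannane, which has no regiochemical choice, should give (2R,3R)-8-allyl-3-(TBSO)-7-methoxy-5-(TIPSO)-2-[4-(TIPSO)phenyl]chroman-4-one F8. Cross-metathesis of F8 with excess 2-methyl-2-butene (second-generation Grubbs catalyst, CH2Cl2, 40 °C) then gives 16.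

**Further compounds**

F1 | step 6 | [(2S,3S)-3-[4-(TIPSO)phenyl]oxiran-2-yl]methanol | OC[C@@H]1O[C@H]1c1ccc(O[Si](C(C)C)(C(C)C)C(C)C)cc1
F2 | step 6 | 1-[3-bromo-2-({(1R,2S)-2,3-dihydroxy-1-[4-(TIPSO)phenyl]propyl}oxy)-4-methoxy-6-(TIPSO)phenyl]ethanone | CC(=O)c1c(O[Si](C(C)C)(C(C)C)C(C)C)cc(OC)c(Br)c1O[C@H](c1ccc(O[Si](C(C)C)(C(C)C)C(C)C)cc1)[C@@H](O)CO
F3 | step 8 | 1-[3-bromo-4-methoxy-2-({(1S)-1-[4-(TIPSO)phenyl]prop-2-en-1-yl}oxy)-6-(TIPSO)phenyl]ethanol (both carbinol epimers) | CC(O)c1c(O[Si](C(C)C)(C(C)C)C(C)C)cc(OC)c(Br)c1O[C@H](c1ccc(O[Si](C(C)C)(C(C)C)C(C)C)cc1)C=C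
F4 | step 8 | 3-bromo-1-ethenyl-4-methoxy-2-({(1S)-1-[4-(TIPSO)phenyl]prop-2-en-1-yl}oxy)-6-(TIPSO)benzene | C=Cc1c(O[Si](C(C)C)(C(C)C)C(C)C)cc(OC)c(Br)c1O[C@H](c1ccc(O[Si](C(C)C)(C(C)C)C(C)C)cc1)C=C
F5 | step 8 | (2S)-8-bromo-7-methoxy-5-(TIPSO)-2-[4-(TIPSO)phenyl]-2H-chromene | COc1cc(O[Si](C(C)C)(C(C)C)C(C)C)c2c(c1Br)O[C@H](c1ccc(O[Si](C(C)C)(C(C)C)C(C)C)cc1)C=C2
F6 | step 8 | (2R,3S,4S)-8-bromo-7-methoxy-5-(TIPSO)-2-[4-(TIPSO)phenyl]chromane-3,4-diol | COc1cc(O[Si](C(C)C)(C(C)C)C(C)C)c2c(c1Br)O[C@H](c1ccc(O[Si](C(C)C)(C(C)C)C(C)C)cc1)[C@@H](O)[C@H]2O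
F7 | step 8 | (2R,3R)-8-bromo-3-hydroxy-7-methoxy-5-(TIPSO)-2-[4-(TIPSO)phenyl]chroman-4-one | COc1cc(O[Si](C(C)C)(C(C)C)C(C)C)c2c(c1Br)O[C@H](c1ccc(O[Si](C(C)C)(C(C)C)C(C)C)cc1)[C@@H](O)C2=O
F8 | step 10 | (2R,3R)-8-allyl-3-(TBSO)-7-methoxy-5-(TIPSO)-2-[4-(TIPSO)phenyl]chroman-4-one | COc1cc(O[Si](C(C)C)(C(C)C)C(C)C)c2c(c1CC=C)O[C@H](c1ccc(O[Si](C(C)C)(C(C)C)C(C)C)cc1)[C@@H](O[Si](C)(C)C(C)(C)C)C2=O
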